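**Retrosynthetic overview**

1. The target is a (2S)-5,7-dihydroxyflavanone whose ring B (3',5'-dimethoxy) carries at O4' a threo (7R,8R) 1-(4-hydroxyphenyl)glycerol unit. Ring C is the only ring made in the route and is closed last; rings A, B and the phenol ring are bought.
2. Key disconnection: O1–C2 and C4–C4a together, back to the phloroglucinol monoester 18 of the complete cinnamic acid (photo-Fries acyl shift, then enzyme-guided oxa-Michael closure).
3. Enabling feature: the threefold-symmetric 1,3,5-trioxygenated ring A (O1 on C8a, OH on C5, OH on C7). Every ring CH lies between two oxygens, so any acyl shift gives the same 2,4,6-trihydroxyaryl ketone, and either flanking hydroxyl closes ring C to the same flavanone.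
4. Ester C–O: cinnamic acid 15 plus phloroglucinol. C2–C1': Heck reaction of aryl bromide 13 with acrylic acid.
5. C7–C8: Evans syn-aldol of the aryloxyacetyl oxazolidinone 7 with 4-silyloxybenzaldehyde 8, which sets (7R,8R).

Key step: step 9

Assumption: recombinant chalcone isomerase (Medicago sativa enzyme expressed in E. coli) serves as a catalyst and is not counted as a starting material.

**Route**

Step 1
Reactants: 1 4-bromo-2,6-dimethoxyphenol; 2 ethyl bromoacetate
Product: 4 2-(4-bromo-2,6-dimethoxyphenoxy)acetic acid, via ethyl ester 3 (not isolated)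
Conditions: K2CO3, acetone, reflux; then aq. NaOH, rt; HCl to pH 2
Reagents that add atoms: sodium hydroxide, [Na+].[OH-]
Why: Williamson ether synthesis of the hindered phenoxide with the reactive α-bromo ester, then saponification in the same pot; no stereocentre is formed.

Step 2
Reactants: 4 2-(4-bromo-2,6-dimethoxyphenoxy)acetic acid; 5 (S)-4-benzyl-1,3-oxazolidin-2-one
Product: 7 (S)-4-benzyl-3-[2-(4-bromo-2,6-dimethoxyphenoxy)acetyl]-1,3-oxazolidin-2-one, via mixed pivalic anhydride 6 (not isolated)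
Conditions: pivaloyl chloride, Et3N, THF, −20 °C; then 5, LiCl, −20 °C to rt
Reagents that add atoms: none
Why: N-acylation of the oxazolidinone through the mixed pivalic anhydride is the standard entry to Evans imides, and the hindered pivaloyl carbonyl should not compete.

Step 3
Reactants: 7 (S)-4-benzyl-3-[2-(4-bromo-2,6-dimethoxyphenoxy)acetyl]-1,3-oxazolidin-2-one; 8 4-(tert-butyldimethylsilyloxy)benzaldehyde
Product: 11 (S)-4-benzyl-3-[(2S,3R)-2-(4-bromo-2,6-dimethoxyphenoxy)-3-[4-(tert-butyldimethylsilyloxy)phenyl]-3-hydroxypropanoyl]-1,3-oxazolidin-2-one, via boron enolate 9 (not isolated), via boron aldolate 10 (not isolated)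
Conditions: Bu2BOTf, iPr2NEt, CH2Cl2, 0 °C; 8, −78 to 0 °C; pH 7 buffer, MeOH, H2O2
Reagents that add atoms: none
Why: Evans syn-aldol reaction, in which the Z-configured dibutylboron glycolate enolate should react through a closed chair (Zimmerman–Traxler) transition state on the face away from the benzyl group of the (S)-auxiliary, setting C8 and C7 together as the syn (threo) pair that becomes (7R,8R).

Step 4
Reactants: 11 the syn-aldol imide
Product: 12 (1R,2R)-2-(4-bromo-2,6-dimethoxyphenoxy)-1-[4-(tert-butyldimethylsilyloxy)phenyl]propane-1,3-diol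
Conditions: LiBH4, THF, MeOH (1 equiv), 0 °C
Reagents that add atoms: none
Why: reductive removal of the auxiliary, since LiBH4 attacks the exocyclic imide carbonyl selectively, should give the primary alcohol without touching C8, whose descriptor becomes R only through the change of priorities.

Step 5
Reactants: 12 the 1,3-diol
Product: 13 5-bromo-2-{[(1R,2R)-1,3-bis(tert-butyldimethylsilyloxy)-1-[4-(tert-butyldimethylsilyloxy)phenyl]propan-2-yl]oxy}-1,3-dimethoxybenzene
Conditions: TBSOTf, 2,6-lutidine, CH2Cl2, −78 to 0 °C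
Reagents that add atoms: tert-butyldimethylsilyl triflate, CC(C)(C)[Si](C)(C)OS(=O)(=O)C(F)(F)F
Why: silylation with the silyl triflate and lutidine should protect the primary and the hindered benzylic hydroxyl under basic, non-ionising conditions, so C7 keeps its configuration.

Step 6
Reactants: 13 the tris-silylated aryl bromide; 14 acrylic acid
Product: 15 (E)-3-[4-{[(1R,2R)-1,3-bis(tert-butyldimethylsilyloxy)-1-[4-(tert-butyldimethylsilyloxy)phenyl]propan-2-yl]oxy}-3,5-dimethoxyphenyl]prop-2-enoic acid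
Conditions: Pd(OAc)2 (5 mol%), P(o-tol)3, Et3N, MeCN, 85 °C
Reagents that add atoms: none
Why: Mizoroki–Heck reaction of the aryl bromide with acrylic acid should give the (E)-cinnamic acid directly (syn insertion, syn β-hydride elimination), which avoids a later ester hydrolysis that the aryl silyl ether would not survive.

Step 7
Reactants: 15 the silylated cinnamic acid; 16 phloroglucinol (anhydrous, 5 equiv)
Product: 17 3,5-dihydroxyphenyl (E)-3-[4-{[(1R,2R)-1,3-bis(tert-butyldimethylsilyloxy)-1-[4-(tert-butyldimethylsilyloxy)phenyl]propan-2-yl]oxy}-3,5-dimethoxyphenyl]prop-2-enoate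
Conditions: DCC, DMAP (cat.), THF, 0 °C to rt
Reagents that add atoms: none
Why: Steglich esterification, in which an excess of the cheap triphenol should make the monoester the main product and the equivalence of its three hydroxyls removes any regiochemical question.

Step 8
Reactants: 17 the silylated 3,5-dihydroxyphenyl ester
Product: 18 3,5-dihydroxyphenyl (E)-3-[4-{[(1R,2R)-1,3-dihydroxy-1-(4-hydroxyphenyl)propan-2-yl]oxy}-3,5-dimethoxyphenyl]prop-2-enoate
Conditions: HF·pyridine, pyridine, THF, 0 °C to rt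
Reagents that add atoms: none
Why: fluoride cleavage of the three silyl ethers under buffered, weakly acidic conditions should leave intact both the aryl ester, which is labile to base but not to acid, and the benzylic centre.

Step 9
Reactants: 18 the free 3,5-dihydroxyphenyl cinnamate
Product: 21 (2S)-5,7-dihydroxy-2-[4-{[(1R,2R)-1,3-dihydroxy-1-(4-hydroxyphenyl)propan-2-yl]oxy}-3,5-dimethoxyphenyl]chroman-4-one, via acylcyclohexadienone 19 (not isolated), via chalcone 20 (not isolated)
Conditions: hν (310 nm), degassed MeCN/H2O 4:1, flow reactor, 20 °C; effluent run directly into chalcone isomerase, phosphate buffer pH 7.0 (final MeCN ≤ 10%), 25 °C, dark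
Reagents that add atoms: none
Why: Proposed new method: light absorbed by the aryl cinnamate of 18 homolyses the ArO–C(=O) bond, the caged 3,5-dihydroxyphenoxyl/cinnamoyl radical pair recombines at a ring carbon (C4–C4a bond) and dienone 19 enolises to chalcone 20, whose 2'-phenoxide is then held by the enzyme for conjugate addition to the enone β-carbon (O1–C2 bond). The closest known reaction types are the photo-Fries rearrangement of hydroxyphenyl cinnamates to 2'-hydroxychalcones and the chalcone isomerase cyclisation of 6'-hydroxychalcones to (2S)-flavanones; new is their telescoping on a chalcone whose ring B carries a large para ether, which is expected to point out of the active-site cleft because the enzyme recognises ring A and the enone. Ring C, the only ring formed, closes by a 6-endo-trig oxa-Michael addition. The single new stereocentre C2 is under catalyst control, the active site exposing the enone face that leads to (2S), since the side-chain centres are too remote to bias it. Two selectivities are needed: the site of acyl migration, which the threefold symmetry of ring A makes irrelevant (ortho and para shifts give the same 2,4,6-trihydroxyaryl ketone and both flanking hydroxyls close to the same flavanone), and enzyme-controlled over uncatalysed closure, secured by neutral pH, darkness and 25 °C, where the background reaction is slow. As the last step at neutral pH it also spares the base-labile C2 centre of the 5-hydroxyflavanone from later epimerisation.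

**Compound list**

1 | 4-bromo-2,6-dimethoxyphenol | COc1cc(Br)cc(OC)c1O | starting material
2 | ethyl bromoacetate | CCOC(=O)CBr | starting material
3 | ethyl 2-(4-bromo-2,6-dimethoxyphenoxy)acetate | CCOC(=O)COc1c(OC)cc(Br)cc1OC | intermediate
4 | 2-(4-bromo-2,6-dimethoxyphenoxy)acetic acid | OC(=O)COc1c(OC)cc(Br)cc1OC | intermediate
5 | (S)-4-benzyl-1,3-oxazolidin-2-one | O=C1N[C@@H](Cc2ccccc2)CO1 | starting material
6 | 2-(4-bromo-2,6-dimethoxyphenoxy)acetic pivalic anhydride | CC(C)(C)C(=O)OC(=O)COc1c(OC)cc(Br)cc1OC | intermediate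
7 | (S)-4-benzyl-3-[2-(4-bromo-2,6-dimethoxyphenoxy)acetyl]-1,3-oxazolidin-2-one | O=C(COc1c(OC)cc(Br)cc1OC)N1C(=O)OC[C@@H]1Cc1ccccc1 | intermediate
8 | 4-(tert-butyldimethylsilyloxy)benzaldehyde | CC(C)(C)[Si](C)(C)Oc1ccc(C=O)cc1 | starting material
9 | (Z)-dibutylboron enolate of imide 7 | CCCCB(CCCC)O/C(=C\Oc1c(OC)cc(Br)cc1OC)N1C(=O)OC[C@@H]1Cc1ccccc1 | intermediate
10 | O-dibutylboryl aldolate of imide 11 | COc1cc(Br)cc(OC)c1O[C@H](C(=O)N1C(=O)OC[C@@H]1Cc1ccccc1)[C@H](OB(CCCC)CCCC)c1ccc(O[Si](C)(C)C(C)(C)C)cc1 | intermediate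
11 | (S)-4-benzyl-3-[(2S,3R)-2-(4-bromo-2,6-dimethoxyphenoxy)-3-[4-(tert-butyldimethylsilyloxy)phenyl]-3-hydroxypropanoyl]-1,3-oxazolidin-2-one | COc1cc(Br)cc(OC)c1O[C@H](C(=O)N1C(=O)OC[C@@H]1Cc1ccccc1)[C@H](O)c1ccc(O[Si](C)(C)C(C)(C)C)cc1 | intermediate
12 | (1R,2R)-2-(4-bromo-2,6-dimethoxyphenoxy)-1-[4-(tert-butyldimethylsilyloxy)phenyl]propane-1,3-diol | COc1cc(Br)cc(OC)c1O[C@H](CO)[C@H](O)c1ccc(O[Si](C)(C)C(C)(C)C)cc1 | intermediate
13 | 5-bromo-2-{[(1R,2R)-1,3-bis(tert-butyldimethylsilyloxy)-1-[4-(tert-butyldimethylsilyloxy)phenyl]propan-2-yl]oxy}-1,3-dimethoxybenzene | COc1cc(Br)cc(OC)c1O[C@H](CO[Si](C)(C)C(C)(C)C)[C@H](O[Si](C)(C)C(C)(C)C)c1ccc(O[Si](C)(C)C(C)(C)C)cc1 | intermediate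
14 | acrylic acid | C=CC(=O)O | starting material
15 | (E)-3-[4-{[(1R,2R)-1,3-bis(tert-butyldimethylsilyloxy)-1-[4-(tert-butyldimethylsilyloxy)phenyl]propan-2-yl]oxy}-3,5-dimethoxyphenyl]prop-2-enoic acid | COc1cc(/C=C/C(=O)O)cc(OC)c1O[C@H](CO[Si](C)(C)C(C)(C)C)[C@H](O[Si](C)(C)C(C)(C)C)c1ccc(O[Si](C)(C)C(C)(C)C)cc1 | intermediate
16 | phloroglucinol (benzene-1,3,5-triol) | Oc1cc(O)cc(O)c1 | starting material
17 | 3,5-dihydroxyphenyl (E)-3-[4-{[(1R,2R)-1,3-bis(tert-butyldimethylsilyloxy)-1-[4-(tert-butyldimethylsilyloxy)phenyl]propan-2-yl]oxy}-3,5-dimethoxyphenyl]prop-2-enoate | COc1cc(/C=C/C(=O)Oc2cc(O)cc(O)c2)cc(OC)c1O[C@H](CO[Si](C)(C)C(C)(C)C)[C@H](O[Si](C)(C)C(C)(C)C)c1ccc(O[Si](C)(C)C(C)(C)C)cc1 | intermediate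
18 | 3,5-dihydroxyphenyl (E)-3-[4-{[(1R,2R)-1,3-dihydroxy-1-(4-hydroxyphenyl)propan-2-yl]oxy}-3,5-dimethoxyphenyl]prop-2-enoate | COc1cc(/C=C/C(=O)Oc2cc(O)cc(O)c2)cc(OC)c1O[C@H](CO)[C@H](O)c1ccc(O)cc1 | intermediate
19 | 6-acyl-3,5-dihydroxycyclohexa-2,4-dien-1-one (acyl = the (E)-cinnamoyl group of 18; keto tautomer of 20) | COc1cc(/C=C/C(=O)C2C(=O)C=C(O)C=C2O)cc(OC)c1O[C@H](CO)[C@H](O)c1ccc(O)cc1 | intermediate
20 | (E)-3-[4-{[(1R,2R)-1,3-dihydroxy-1-(4-hydroxyphenyl)propan-2-yl]oxy}-3,5-dimethoxyphenyl]-1-(2,4,6-trihydroxyphenyl)prop-2-en-1-one | COc1cc(/C=C/C(=O)c2c(O)cc(O)cc2O)cc(OC)c1O[C@H](CO)[C@H](O)c1ccc(O)cc1 | intermediate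
21 | (2S)-5,7-dihydroxy-2-[4-{[(1R,2R)-1,3-dihydroxy-1-(4-hydroxyphenyl)propan-2-yl]oxy}-3,5-dimethoxyphenyl]chroman-4-one | COc1cc([C@@H]2CC(=O)c3c(O)cc(O)cc3O2)cc(OC)c1O[C@H](CO)[C@H](O)c1ccc(O)cc1 | target

**Step count and risks**

Total step count: 9. Longest linear sequence: 9 steps (1 to 21).

Steps most likely to fail:

1. Step 9. The excited cinnamate may relax mainly by E/Z isomerisation, or the radical pair may escape the solvent cage, so that little chalcone forms. The enzyme may also fail to bind a chalcone with so large a ring B ether; the slow uncatalysed closure would then take over and facial control at C2 would be lost. The fallback uses known chemistry only, sets out from 13 and comes back at 21. Bromine–lithium exchange on 13 (n-BuLi, THF, −78 °C) and a DMF quench should give the aldehyde F1. Claisen–Schmidt condensation of F1 with commercial 1-[2,4-bis(benzyloxy)-6-hydroxyphenyl]ethanone (KOH, EtOH/THF, rt), in which the aryl silyl ether is cleaved as well, should give the chalcone F2. NaOAc in refluxing EtOH should close F2 to the flavanone F3, formed as both C2 epimers. HF·pyridine should then free the side-chain diol F4, and hydrogenolysis (H2, Pd/C, EtOAc) should give 21 together with its (2R)-epimer F5. The two should be separable by preparative HPLC on a chiral stationary phase, and F5 can be re-equilibrated at C2 through the chalcone with mild base and recycled.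

2. Step 3. Incomplete enolisation, or an open, chelated transition state brought about by the two ortho-methoxy groups, would erode the syn selectivity, and retro-aldol cleavage of the electron-rich benzylic aldolate may lower conversion. The fallback replaces auxiliary control by catalyst control; it sets out from 3 (isolated after the alkylation stage of step 1 instead of being saponified) and comes back at 12. Aldol addition of the lithium enolate of 3 (LiN(iPr)2, THF, −78 °C) to 8 should give the hydroxy ester F6 as a mixture of stereoisomers, and Dess–Martin periodinane should oxidise it to the configurationally labile β-keto ester F7. Asymmetric transfer hydrogenation with dynamic kinetic resolution (RuCl[(S,S)-TsDPEN](p-cymene), HCO2H/Et3N, CH2Cl2, 30 °C), a reaction type known to turn α-alkoxy β-keto esters into syn α-alkoxy β-hydroxy esters, should give the syn-hydroxy ester F8. The catalyst antipode is chosen by the aryl ketone model. LiBH4 (THF, 0 °C) then reduces the ester to the diol 12.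

3. Step 7. Over-acylation of phloroglucinol to bis- and tris-esters, and slow acylation of the weakly nucleophilic phenol with N-acylurea formation, would waste the advanced acid. The fallback moves the statistical event to the cheap triphenol; it sets out from 15 and 16 and comes back at 18. Silylation of 16 (TBSCl, 2 equiv, imidazole, DMF) and chromatographic separation should give 3,5-bis(tert-butyldimethylsilyloxy)phenol F9, which has a single free hydroxyl. Steglich esterification of 15 with F9 (DCC, DMAP, CH2Cl2) should give the pentasilyl ester F10, and HF·pyridine should remove all five silyl groups in one operation to give 18.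

**Further compounds**

F1 | step 9 | 4-{[(1R,2R)-1,3-bis(tert-butyldimethylsilyloxy)-1-[4-(tert-butyldimethylsilyloxy)phenyl]propan-2-yl]oxy}-3,5-dimethoxybenzaldehyde | COc1cc(C=O)cc(OC)c1O[C@H](CO[Si](C)(C)C(C)(C)C)[C@H](O[Si](C)(C)C(C)(C)C)c1ccc(O[Si](C)(C)C(C)(C)C)cc1
F2 | step 9 | (E)-1-[2,4-bis(benzyloxy)-6-hydroxyphenyl]-3-[4-{[(1R,2R)-1,3-bis(tert-butyldimethylsilyloxy)-1-(4-hydroxyphenyl)propan-2-yl]oxy}-3,5-dimethoxyphenyl]prop-2-en-1-one | COc1cc(/C=C/C(=O)c2c(O)cc(OCc3ccccc3)cc2OCc2ccccc2)cc(OC)c1O[C@H](CO[Si](C)(C)C(C)(C)C)[C@H](O[Si](C)(C)C(C)(C)C)c1ccc(O)cc1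
F3 | step 9 | 5,7-bis(benzyloxy)-2-[4-{[(1R,2R)-1,3-bis(tert-butyldimethylsilyloxy)-1-(4-hydroxyphenyl)propan-2-yl]oxy}-3,5-dimethoxyphenyl]chroman-4-one (both C2 epimers) | COc1cc(C2CC(=O)c3c(OCc4ccccc4)cc(OCc4ccccc4)cc3O2)cc(OC)c1O[C@H](CO[Si](C)(C)C(C)(C)C)[C@H](O[Si](C)(C)C(C)(C)C)c1ccc(O)cc1
F4 | step 9 | 5,7-bis(benzyloxy)-2-[4-{[(1R,2R)-1,3-dihydroxy-1-(4-hydroxyphenyl)propan-2-yl]oxy}-3,5-dimethoxyphenyl]chroman-4-one (both C2 epimers) | COc1cc(C2CC(=O)c3c(OCc4ccccc4)cc(OCc4ccccc4)cc3O2)cc(OC)c1O[C@H](CO)[C@H](O)c1ccc(O)cc1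
F5 | step 9 | (2R)-5,7-dihydroxy-2-[4-{[(1R,2R)-1,3-dihydroxy-1-(4-hydroxyphenyl)propan-2-yl]oxy}-3,5-dimethoxyphenyl]chroman-4-one | COc1cc([C@H]2CC(=O)c3c(O)cc(O)cc3O2)cc(OC)c1O[C@H](CO)[C@H](O)c1ccc(O)cc1
F6 | step 3 | ethyl 2-(4-bromo-2,6-dimethoxyphenoxy)-3-[4-(tert-butyldimethylsilyloxy)phenyl]-3-hydroxypropanoate (stereoisomer mixture) | CCOC(=O)C(Oc1c(OC)cc(Br)cc1OC)C(O)c1ccc(O[Si](C)(C)C(C)(C)C)cc1
F7 | step 3 | ethyl 2-(4-bromo-2,6-dimethoxyphenoxy)-3-[4-(tert-butyldimethylsilyloxy)phenyl]-3-oxopropanoate (racemic) | CCOC(=O)C(Oc1c(OC)cc(Br)cc1OC)C(=O)c1ccc(O[Si](C)(C)C(C)(C)C)cc1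
F8 | step 3 | ethyl (2S,3R)-2-(4-bromo-2,6-dimethoxyphenoxy)-3-[4-(tert-butyldimethylsilyloxy)phenyl]-3-hydroxypropanoate | CCOC(=O)[C@@H](Oc1c(OC)cc(Br)cc1OC)[C@H](O)c1ccc(O[Si](C)(C)C(C)(C)C)cc1
F9 | step 7 | 3,5-bis(tert-butyldimethylsilyloxy)phenol | CC(C)(C)[Si](C)(C)Oc1cc(O)cc(O[Si](C)(C)C(C)(C)C)c1
F10 | step 7 | 3,5-bis(tert-butyldimethylsilyloxy)phenyl (E)-3-[4-{[(1R,2R)-1,3-bis(tert-butyldimethylsilyloxy)-1-[4-(tert-butyldimethylsilyloxy)phenyl]propan-2-yl]oxy}-3,5-dimethoxyphenyl]prop-2-enoate | COc1cc(/C=C/C(=O)Oc2cc(O[Si](C)(C)C(C)(C)C)cc(O[Si](C)(C)C(C)(C)C)c2)cc(OC)c1O[C@H](CO[Si](C)(C)C(C)(C)C)[C@H](O[Si](C)(C)C(C)(C)C)c1ccc(O[Si](C)(C)C(C)(C)C)cc1
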